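**Retrosynthetic overview**

1. Numbering as in germacranolides: C1=C10 with C14HO on C10, C4=C5 with C15H2OH on C4, lactone O on C6, lactone carbon C11 on C7, ester O on C8. The last operations are cleavage of the C15 silyl ether and a Mitsunobu inversion at C8 that installs the isovalerate.
2. Key disconnection: the whole α-methylene-γ-butyrolactone (O–C6 and C11–C7) is removed as 2-bromoacrylic acid from a monocyclic cyclodecatriene enal by a palladium-catalysed [3+2] carbo-oxygenation of its C4=C5–C6=C7 diene.
3. Enabling feature: the lactone oxygen sits on C6, allylic to the ring C4=C5 bond, and C11 sits on the adjacent C7. The lactone ring is therefore the 1,2-adduct of a 1-carboxyvinyl unit to the C6=C7 end of a ring-cis,ring-cis 1,3-diene, formed through a C4–C5–C6 allylpalladium that the carboxylate closes at C6.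
4. The cyclodecatriene comes from ene–diene ring-closing metathesis (C6=C7) of an acyclic trienal. That trienal is assembled by aldol condensation (C1=C10) of (R)-γ-vinylbutyrolactone with a dienal whose C4=C5 geometry is set by anti-carbomagnesiation of an enynol.
5. Ring order: ten-membered carbocycle first (step 12), then the γ-lactone (step 13).

Key step: step 13

Remark: read from the SMILES, the lactone is cis-fused and the C8 ester lies on the same ring face as C11 and O6; both enantiomers of 5-(hydroxymethyl)oxolan-2-one are taken to be commercial.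

**Route**

Step 1
Reactants: 1 prop-2-yn-1-ol; 2 bromoethene
Product: 3 pent-4-en-2-yn-1-ol
Conditions: PdCl2(PPh3)2 (2 mol %), CuI (4 mol %), i-Pr2NH, THF, 0 °C to rt
Reagents that add atoms: none
Why: Sonogashira coupling of a terminal alkyne with a vinyl bromide is general and tolerates the free primary alcohol; no stereocentre is formed.

Step 2
Reactants: 3 pent-4-en-2-yn-1-ol; 4 [2-(1,3-dioxolan-2-yl)ethyl]magnesium bromide
Product: 6 (2E)-2-[2-(1,3-dioxolan-2-yl)ethyl]penta-2,4-dien-1-ol, via chelated vinylmagnesium alkoxide 5 (not isolated)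
Conditions: 4 (3 equiv), CuI (10 mol %), THF, -20 °C to rt; then aq. NH4Cl
Reagents that add atoms: none
Why: Copper-catalysed anti-carbomagnesiation of a propargylic alcohol places the alkyl group on the alkyne carbon next to the carbinol and magnesium on the distal carbon inside a five-membered alkoxide chelate, so that protonation leaves the new chain (C3) cis to the vinyl group (C6), which is the ring-cis C4=C5 geometry of the target.

Step 3
Reactants: 6 (2E)-2-[2-(1,3-dioxolan-2-yl)ethyl]penta-2,4-dien-1-ol
Product: 7 tert-butyl({(2E)-2-[2-(1,3-dioxolan-2-yl)ethyl]penta-2,4-dien-1-yl}oxy)diphenylsilane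
Conditions: TBDPSCl, imidazole, DMF, 0 °C to rt
Reagents that add atoms: tert-butyl(chloro)diphenylsilane, CC(C)(C)[Si](Cl)(c1ccccc1)c1ccccc1
Why: Silylation of the primary allylic alcohol is routine, and the tert-butyldiphenylsilyl ether is chosen because it should survive acid, base, palladium and the later cleavage of a triethylsilyl ether.

Step 4
Reactants: 7 tert-butyl({(2E)-2-[2-(1,3-dioxolan-2-yl)ethyl]penta-2,4-dien-1-yl}oxy)diphenylsilane
Product: 8 (4E)-4-({[tert-butyl(diphenyl)silyl]oxy}methyl)hepta-4,6-dienal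
Conditions: PPTS, acetone–H2O (10:1), 55 °C
Reagents that add atoms: water, O
Why: Acid-catalysed transacetalisation of the dioxolane in wet acetone frees the C1 aldehyde under conditions that should leave the silyl ether and the diene untouched.

Step 5
Reactants: 9 (5R)-5-(hydroxymethyl)oxolan-2-one
Product: 10 (2R)-5-oxooxolane-2-carbaldehyde
Conditions: (COCl)2, DMSO, CH2Cl2, -78 °C; then Et3N, -78 to 0 °C
Reagents that add atoms: none
Why: Swern oxidation gives the aldehyde at low temperature without epimerising the adjacent lactone stereocentre (the future C8).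

Step 6
Reactants: 10 (2R)-5-oxooxolane-2-carbaldehyde
Product: 11 (5R)-5-ethenyloxolan-2-one
Conditions: Ph3PCH3Br, KN(SiMe3)2, THF, -78 to 0 °C
Reagents that add atoms: methyltriphenylphosphonium bromide, C[P+](c1ccccc1)(c1ccccc1)c1ccccc1.[Br-]
Why: Wittig methylenation with a non-stabilised ylide at low temperature should add to the aldehyde (making C7) faster than it attacks the lactone or enolises the aldehyde, so the C8 configuration is kept.

Step 7
Reactants: 11 (5R)-5-ethenyloxolan-2-one; 8 (4E)-4-({[tert-butyl(diphenyl)silyl]oxy}methyl)hepta-4,6-dienal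
Product: 13 (5R)-3-[(4E)-4-({[tert-butyl(diphenyl)silyl]oxy}methyl)-1-hydroxyhepta-4,6-dien-1-yl]-5-ethenyloxolan-2-one (mixture of diastereomers at the two new centres), via lithium enolate 12 (not isolated)
Conditions: LiN(SiMe3)2, THF, -78 °C; then 8; aq. NH4Cl
Reagents that add atoms: none
Why: Aldol addition of the lactone lithium enolate to the aldehyde forms the C1–C10 bond; the two new stereocentres need no control because both are removed in step 8, and C8 is not touched.

Step 8
Reactants: 13 (5R)-3-[(4E)-4-({[tert-butyl(diphenyl)silyl]oxy}methyl)-1-hydroxyhepta-4,6-dien-1-yl]-5-ethenyloxolan-2-one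
Product: 15 (3E,5R)-3-[(4E)-4-({[tert-butyl(diphenyl)silyl]oxy}methyl)hepta-4,6-dien-1-ylidene]-5-ethenyloxolan-2-one, via mesylate 14 (not isolated)
Conditions: MsCl, Et3N, CH2Cl2, -20 °C; then DBU, 0 °C to rt
Reagents that add atoms: none
Why: Mesylation and base-induced E1cB elimination give the α-alkylidene lactone, and the E isomer (C2 trans to the carbonyl and cis to C9) should dominate as the thermodynamically preferred geometry of α-alkylidene-γ-butyrolactones, which is the ring-cis C1=C10 geometry of the target.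

Step 9
Reactants: 15 (3E,5R)-3-[(4E)-4-({[tert-butyl(diphenyl)silyl]oxy}methyl)hepta-4,6-dien-1-ylidene]-5-ethenyloxolan-2-one
Product: 16 (2E,6E)-6-({[tert-butyl(diphenyl)silyl]oxy}methyl)-2-[(2R)-2-hydroxybut-3-en-1-yl]-N-methoxy-N-methylnona-2,6,8-trienamide
Conditions: MeNH(OMe)·HCl, AlMe3, CH2Cl2, 0 °C to rt; aq. KNaC4H4O6
Reagents that add atoms: N,O-dimethylhydroxylamine hydrochloride, CNOC.Cl
Why: Weinreb amide formation by aminolysis of the lactone with the aluminium amide opens the ring at the acyl carbon, so the C8–O bond and the alkene geometries are untouched.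

Step 10
Reactants: 16 (2E,6E)-6-({[tert-butyl(diphenyl)silyl]oxy}methyl)-2-[(2R)-2-hydroxybut-3-en-1-yl]-N-methoxy-N-methylnona-2,6,8-trienamide
Product: 17 (2E,6E)-6-({[tert-butyl(diphenyl)silyl]oxy}methyl)-N-methoxy-N-methyl-2-{(2R)-2-[(triethylsilyl)oxy]but-3-en-1-yl}nona-2,6,8-trienamide
Conditions: TESCl, imidazole, CH2Cl2, 0 °C
Reagents that add atoms: chlorotriethylsilane, CC[Si](Cl)(CC)CC
Why: Silylation of the secondary allylic alcohol prevents relactonisation and installs the labile silyl ether whose later cleavage exposes C8–OH selectively beside the tert-butyldiphenylsilyl ether.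

Step 11
Reactants: 17 (2E,6E)-6-({[tert-butyl(diphenyl)silyl]oxy}methyl)-N-methoxy-N-methyl-2-{(2R)-2-[(triethylsilyl)oxy]but-3-en-1-yl}nona-2,6,8-trienamide
Product: 18 (2E,6E)-6-({[tert-butyl(diphenyl)silyl]oxy}methyl)-2-{(2R)-2-[(triethylsilyl)oxy]but-3-en-1-yl}nona-2,6,8-trienal
Conditions: i-Bu2AlH, THF, -78 °C; aq. KNaC4H4O6
Reagents that add atoms: none
Why: Reduction of an N-methoxy-N-methyl amide with i-Bu2AlH at low temperature stops at the aldehyde, which should give the C14 enal without touching the silyl ethers or the alkenes.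

Step 12
Reactants: 18 (2E,6E)-6-({[tert-butyl(diphenyl)silyl]oxy}methyl)-2-{(2R)-2-[(triethylsilyl)oxy]but-3-en-1-yl}nona-2,6,8-trienal
Product: 19 (1E,5E,7Z,9R)-5-({[tert-butyl(diphenyl)silyl]oxy}methyl)-9-[(triethylsilyl)oxy]cyclodeca-1,5,7-triene-1-carbaldehyde
Conditions: RuCl2(=CHPh)(H2IMes)(PCy3) (second-generation Grubbs catalyst, 10 mol %), CH2Cl2 (1 mM), 40 °C
Reagents that add atoms: none
Why: Ene–diene ring-closing metathesis joins the two terminal alkenes with loss of ethene (the trisubstituted and electron-poor double bonds are inert), the two ring-cis trisubstituted alkenes bring the chain ends together, and a ten-membered ring flanked by these units can hold the new C6=C7 bond only as the Z isomer.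

Step 13
Reactants: 19 (1E,5E,7Z,9R)-5-({[tert-butyl(diphenyl)silyl]oxy}methyl)-9-[(triethylsilyl)oxy]cyclodeca-1,5,7-triene-1-carbaldehyde; 20 2-bromoprop-2-enoic acid
Product: 22 (3aR,4R,6E,10E,11aR)-10-({[tert-butyl(diphenyl)silyl]oxy}methyl)-3-methylidene-2-oxo-4-[(triethylsilyl)oxy]-2,3,3a,4,5,8,9,11a-octahydrocyclodeca[b]furan-6-carbaldehyde, via allylpalladium carboxylate 21 (not isolated)
Conditions: 20 (2.5 equiv), Pd(OAc)2 (10 mol %), P(t-Bu)3·HBF4 (20 mol %), K2CO3 (4 equiv), DMF, 60 °C, no chloride additive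
Reagents that add atoms: none
Why: Zerovalent palladium inserts into the C–Br bond of 20, the 1-carboxyvinylpalladium species adds syn across the ring-cis C6=C7 bond with carbon at the less substituted diene terminus C7, the resulting C4–C5–C6 allylpalladium is captured at C6 by the palladium-bound carboxylate, and zerovalent palladium is released; this is the Larock-type heteroannulation of 1,3-dienes by α-haloacrylic acids, a known route to α-methylene-γ-butyrolactones. The one ring closed is the γ-lactone, by 5-exo C–O bond formation at the allyl terminus C6 (reductive elimination from the six-membered oxapalladacycle 21), closure to a seven-membered ring at the fully substituted C4 being disfavoured. C7 is controlled by the C8 stereocentre: allylic 1,3-strain with C5–H keeps H8 in the plane of the ring-cis C6=C7 bond, the ring chain through C9 covers one face, and the vinylpalladium should enter from the periphery, which places C11 trans to the OTES group (the reason why C8 is carried in the R configuration and inverted later). C6 is controlled by C7: palladium and C11 add to the same face of the Z alkene and the oxygen is delivered from palladium, so O6 and C11 should end up cis (cis-fused lactone); one bulky monophosphine and the absence of chloride keep a site on palladium for the carboxylate. The step needs chemoselectivity for the diene over the enal and regioselectivity for C7 over C4, secured by the electron-poor trisubstituted C1=C10 bond and the fully substituted C4 terminus, and the ring holds the allyl unit in its ring-cis form so that the C4=C5 geometry is returned unchanged. The silyl ethers on O8 and O15 are not ionised by palladium, which is why the isovalerate is introduced only afterwards.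

Step 14
Reactants: 22 (3aR,4R,6E,10E,11aR)-10-({[tert-butyl(diphenyl)silyl]oxy}methyl)-3-methylidene-2-oxo-4-[(triethylsilyl)oxy]-2,3,3a,4,5,8,9,11a-octahydrocyclodeca[b]furan-6-carbaldehyde
Product: 23 (3aS,4R,6E,10E,11aR)-10-({[tert-butyl(diphenyl)silyl]oxy}methyl)-4-hydroxy-3-methylidene-2-oxo-2,3,3a,4,5,8,9,11a-octahydrocyclodeca[b]furan-6-carbaldehyde
Conditions: AcOH–THF–H2O (3:1:1), rt
Reagents that add atoms: none
Why: Mild acid solvolysis should remove the secondary triethylsilyl ether much faster than the primary tert-butyldiphenylsilyl ether and leave the enal and the α-methylene lactone untouched.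

Step 15
Reactants: 23 (3aS,4R,6E,10E,11aR)-10-({[tert-butyl(diphenyl)silyl]oxy}methyl)-4-hydroxy-3-methylidene-2-oxo-2,3,3a,4,5,8,9,11a-octahydrocyclodeca[b]furan-6-carbaldehyde; 24 3-methylbutanoic acid
Product: 26 [(3aS,4S,6E,10E,11aR)-10-({[tert-butyl(diphenyl)silyl]oxy}methyl)-6-formyl-3-methylidene-2-oxo-2,3,3a,4,5,8,9,11a-octahydrocyclodeca[b]furan-4-yl] 3-methylbutanoate, via alkoxyphosphonium isovalerate 25 (not isolated)
Conditions: 24 (3 equiv), PPh3, DIAD, toluene, 0 °C to rt
Reagents that add atoms: none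
Why: Mitsunobu esterification activates the C8 hydroxyl as an alkoxyphosphonium ion that the isovalerate displaces by SN2 with inversion, which converts (8R) into the (8S) ester cis to C11 and O6 and installs the acyl group in the same operation.

Step 16
Reactants: 26 [(3aS,4S,6E,10E,11aR)-10-({[tert-butyl(diphenyl)silyl]oxy}methyl)-6-formyl-3-methylidene-2-oxo-2,3,3a,4,5,8,9,11a-octahydrocyclodeca[b]furan-4-yl] 3-methylbutanoate
Product: 27 [(3aS,4S,6E,10E,11aR)-6-formyl-10-(hydroxymethyl)-3-methylidene-2-oxo-2,3,3a,4,5,8,9,11a-octahydrocyclodeca[b]furan-4-yl] 3-methylbutanoate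
Conditions: HF·pyridine, pyridine, THF, 0 °C to rt
Reagents that add atoms: none
Why: Fluoride-mediated desilylation with buffered HF·pyridine cleaves the primary silyl ether without base, so the isovalerate, the enal and the α-methylene lactone should survive.

**Compound list**

1 | prop-2-yn-1-ol | C#CCO | starting material
2 | bromoethene | C=CBr | starting material
3 | pent-4-en-2-yn-1-ol | C=CC#CCO | intermediate
4 | [2-(1,3-dioxolan-2-yl)ethyl]magnesium bromide (solution in THF) | Br[Mg]CCC1OCCO1 | starting material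
5 | 3-ethenyl-4-[2-(1,3-dioxolan-2-yl)ethyl]-2,5-dihydro-1,2-oxamagnesole (chelated vinylmagnesium alkoxide, solvent ligands omitted) | C=CC1=C(CCC2OCCO2)CO[Mg]1 | intermediate
6 | (2E)-2-[2-(1,3-dioxolan-2-yl)ethyl]penta-2,4-dien-1-ol | C=C/C=C(\CCC1OCCO1)CO | intermediate
7 | tert-butyl({(2E)-2-[2-(1,3-dioxolan-2-yl)ethyl]penta-2,4-dien-1-yl}oxy)diphenylsilane | C=C/C=C(\CCC1OCCO1)CO[Si](c1ccccc1)(c1ccccc1)C(C)(C)C | intermediate
8 | (4E)-4-({[tert-butyl(diphenyl)silyl]oxy}methyl)hepta-4,6-dienal | C=C/C=C(\CCC=O)CO[Si](c1ccccc1)(c1ccccc1)C(C)(C)C | intermediate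
9 | (5R)-5-(hydroxymethyl)oxolan-2-one | OC[C@H]1CCC(=O)O1 | starting material
10 | (2R)-5-oxooxolane-2-carbaldehyde | O=C[C@H]1CCC(=O)O1 | intermediate
11 | (5R)-5-ethenyloxolan-2-one | C=C[C@H]1CCC(=O)O1 | intermediate
12 | lithium (5R)-5-ethenyl-4,5-dihydrofuran-2-olate (lithium enolate of 11) | C=C[C@H]1CC=C(O[Li])O1 | intermediate
13 | (5R)-3-[(4E)-4-({[tert-butyl(diphenyl)silyl]oxy}methyl)-1-hydroxyhepta-4,6-dien-1-yl]-5-ethenyloxolan-2-one (diastereomers at lactone C3 and the carbinol carbon) | C=C[C@H]1CC(C(O)CC/C(CO[Si](c2ccccc2)(c2ccccc2)C(C)(C)C)=C\C=C)C(=O)O1 | intermediate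
14 | methanesulfonate of 13 on the carbinol oxygen | C=C[C@H]1CC(C(OS(C)(=O)=O)CC/C(CO[Si](c2ccccc2)(c2ccccc2)C(C)(C)C)=C\C=C)C(=O)O1 | intermediate
15 | (3E,5R)-3-[(4E)-4-({[tert-butyl(diphenyl)silyl]oxy}methyl)hepta-4,6-dien-1-ylidene]-5-ethenyloxolan-2-one | C=C[C@H]1C/C(=C\CC/C(CO[Si](c2ccccc2)(c2ccccc2)C(C)(C)C)=C\C=C)C(=O)O1 | intermediate
16 | (2E,6E)-6-({[tert-butyl(diphenyl)silyl]oxy}methyl)-2-[(2R)-2-hydroxybut-3-en-1-yl]-N-methoxy-N-methylnona-2,6,8-trienamide | C=C[C@H](O)C/C(=C\CC/C(CO[Si](c1ccccc1)(c1ccccc1)C(C)(C)C)=C\C=C)C(=O)N(C)OC | intermediate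
17 | (2E,6E)-6-({[tert-butyl(diphenyl)silyl]oxy}methyl)-N-methoxy-N-methyl-2-{(2R)-2-[(triethylsilyl)oxy]but-3-en-1-yl}nona-2,6,8-trienamide | C=C[C@H](O[Si](CC)(CC)CC)C/C(=C\CC/C(CO[Si](c1ccccc1)(c1ccccc1)C(C)(C)C)=C\C=C)C(=O)N(C)OC | intermediate
18 | (2E,6E)-6-({[tert-butyl(diphenyl)silyl]oxy}methyl)-2-{(2R)-2-[(triethylsilyl)oxy]but-3-en-1-yl}nona-2,6,8-trienal | C=C[C@H](O[Si](CC)(CC)CC)C/C(=C\CC/C(CO[Si](c1ccccc1)(c1ccccc1)C(C)(C)C)=C\C=C)C=O | intermediate
19 | (1E,5E,7Z,9R)-5-({[tert-butyl(diphenyl)silyl]oxy}methyl)-9-[(triethylsilyl)oxy]cyclodeca-1,5,7-triene-1-carbaldehyde (all three ring double bonds ring-cis; germacrane C8 is R) | O=C/C1=C/CC/C(CO[Si](c2ccccc2)(c2ccccc2)C(C)(C)C)=C\C=C/[C@H](O[Si](CC)(CC)CC)C1 | intermediate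
20 | 2-bromoprop-2-enoic acid | C=C(Br)C(=O)O | starting material
21 | divalent palladium complex of the C4–C5–C6 allyl unit and the C12 carboxylate (six-membered oxapalladacycle O–Pd–C6, drawn in the C6-bound form, phosphine omitted; Pd cis to C11) | C=C1C(=O)O[Pd][C@@H]2/C=C(/CO[Si](c3ccccc3)(c3ccccc3)C(C)(C)C)CC/C=C(/C=O)C[C@@H](O[Si](CC)(CC)CC)[C@H]12 | intermediate
22 | (3aR,4R,6E,10E,11aR)-10-({[tert-butyl(diphenyl)silyl]oxy}methyl)-3-methylidene-2-oxo-4-[(triethylsilyl)oxy]-2,3,3a,4,5,8,9,11a-octahydrocyclodeca[b]furan-6-carbaldehyde (cis-fused lactone; OTES trans to C11) | C=C1C(=O)O[C@@H]2/C=C(/CO[Si](c3ccccc3)(c3ccccc3)C(C)(C)C)CC/C=C(/C=O)C[C@@H](O[Si](CC)(CC)CC)[C@H]12 | intermediate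
23 | (3aS,4R,6E,10E,11aR)-10-({[tert-butyl(diphenyl)silyl]oxy}methyl)-4-hydroxy-3-methylidene-2-oxo-2,3,3a,4,5,8,9,11a-octahydrocyclodeca[b]furan-6-carbaldehyde (OH trans to C11) | C=C1C(=O)O[C@@H]2/C=C(/CO[Si](c3ccccc3)(c3ccccc3)C(C)(C)C)CC/C=C(/C=O)C[C@@H](O)[C@H]12 | intermediate
24 | 3-methylbutanoic acid | CC(C)CC(=O)O | starting material
25 | C8 alkoxy(triphenyl)phosphonium 3-methylbutanoate of 23 | C=C1C(=O)O[C@@H]2/C=C(/CO[Si](c3ccccc3)(c3ccccc3)C(C)(C)C)CC/C=C(/C=O)C[C@@H](O[P+](c3ccccc3)(c3ccccc3)c3ccccc3)[C@H]12.CC(C)CC(=O)[O-] | intermediate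
26 | [(3aS,4S,6E,10E,11aR)-10-({[tert-butyl(diphenyl)silyl]oxy}methyl)-6-formyl-3-methylidene-2-oxo-2,3,3a,4,5,8,9,11a-octahydrocyclodeca[b]furan-4-yl] 3-methylbutanoate | C=C1C(=O)O[C@@H]2/C=C(/CO[Si](c3ccccc3)(c3ccccc3)C(C)(C)C)CC/C=C(/C=O)C[C@H](OC(=O)CC(C)C)[C@H]12 | intermediate
27 | [(3aS,4S,6E,10E,11aR)-6-formyl-10-(hydroxymethyl)-3-methylidene-2-oxo-2,3,3a,4,5,8,9,11a-octahydrocyclodeca[b]furan-4-yl] 3-methylbutanoate | C=C1C(=O)O[C@@H]2/C=C(/CO)CC/C=C(/C=O)C[C@H](OC(=O)CC(C)C)[C@H]12 | target

**Totals**

Total step count: 16. Longest linear sequence: 14 steps (steps 1–4, then 7–16).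

**Steps most likely to fail**

Step 13. The vinylpalladium may insert with the wrong regiochemistry or on the shielded face. The allylpalladium may lose a β-hydride to give a triene. The C–O bond may form on the face opposite to palladium and give a trans ring fusion. Zerovalent palladium may re-ionise the allylic lactone.

Step 12. Cross-metathesis may give oligomers in place of ring closure, or the ruthenium carbene may stall on the conjugated diene while the silyloxy-flanked alkene fails to engage. The fallback sets out from 15 and returns at 19, and changes the ring-closing substrate and the order of events. Ring closure is moved to the rigid α-alkylidene lactone 15, in which the five-membered lactone holds C8, C9 and C10 and the allylic oxygen is an unhindered ester oxygen. Metathesis at high dilution should give the bridged bicyclic lactone F1. AlMe3/MeNH(OMe)·HCl opens it to the ring hydroxy amide F2, TESCl/imidazole gives the ring silyl ether amide F3, and i-Bu2AlH at -78 °C gives 19.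

Step 15. The activated alcohol may eliminate toward C9 (the γ-position of the enal). Substitution may be slow because the carboxylate must enter on the ring face that carries the lactone. The free hydroxyl may be intercepted by the C14 aldehyde as a hemiacetal. The fallback sets out from 23 and returns at 26, and inverts C8 by oxidation and reduction instead of substitution. Dess–Martin periodinane gives the 8-ketone F4. NaBH4/CeCl3·7H2O in MeOH at -78 °C (Luche reduction, which spares the α-methylene lactone) should deliver hydride to C8 from the face away from the lactone and also reduce the aldehyde, giving the diol F5 with O8 cis to C11. MnO2 in CH2Cl2 re-oxidises only the allylic primary alcohol to the hydroxy enal F6, and isovaleric anhydride/DMAP gives ester 26.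

**Further compounds**

F1 | step 12 | bridged bicyclic triene lactone (ten-membered ring closed at C6=C7, O8–C14 γ-lactone still in place, C8 R) | O=C1O[C@H]2/C=C\C=C(CO[Si](c3ccccc3)(c3ccccc3)C(C)(C)C)/CC/C=C1\C2
F2 | step 12 | ring-closed N-methoxy-N-methyl amide with free (8R)-hydroxyl | CON(C)C(=O)/C1=C/CC/C(CO[Si](c2ccccc2)(c2ccccc2)C(C)(C)C)=C\C=C/[C@H](O)C1
F3 | step 12 | triethylsilyl ether of F2 | CON(C)C(=O)/C1=C/CC/C(CO[Si](c2ccccc2)(c2ccccc2)C(C)(C)C)=C\C=C/[C@H](O[Si](CC)(CC)CC)C1
F4 | step 15 | 8-oxo analogue of 23 | C=C1C(=O)O[C@@H]2/C=C(/CO[Si](c3ccccc3)(c3ccccc3)C(C)(C)C)CC/C=C(/C=O)CC(=O)[C@H]12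
F5 | step 15 | 8,14-diol with (8S)-hydroxyl cis to C11 | C=C1C(=O)O[C@@H]2/C=C(/CO[Si](c3ccccc3)(c3ccccc3)C(C)(C)C)CC/C=C(/CO)C[C@H](O)[C@H]12
F6 | step 15 | C8 epimer of 23 ((8S)-hydroxy enal) | C=C1C(=O)O[C@@H]2/C=C(/CO[Si](c3ccccc3)(c3ccccc3)C(C)(C)C)CC/C=C(/C=O)C[C@H](O)[C@H]12
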